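**Retrosynthetic overview** (spiro[4.5]decane locants: C1 bears the isobutyrate, C3 the isopropenyl group, C5 is the spiro atom, C8 the ketone, C9 the acetate, C10 the secondary methyl)
1. Endgame: the C9 acetate comes from α′-acetoxylation of the enone; the C1 isobutyrate from reduction and acylation of a spiro 1,8-dione.
2. Key disconnection: the C2–C3 bond of ring A (cyclopentanone). The acetyl enolate carbon of a 4-acetyl-4-prenylcyclohexenone is oxidised to an electrophilic α-keto radical (an enolonium equivalent) and attacks the prenyl alkene. This closes ring A on the quaternary carbon and creates C3 and the isopropenyl group in one operation.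
3. Ring B (cyclohexenone) is made first, by an amine-catalysed asymmetric Robinson annulation of 3-prenylacetylacetone with (E)-pent-3-en-2-one, which sets C10 and the future spiro centre.
4. 3-Prenylacetylacetone comes from acetylacetone and prenyl bromide. Ring order: B, then A.

Assumption: the quinine-derived primary amine is taken to add the diketone to the enone face that gives the R methine (the sense recalled for it in the warfarin series); if the sense is opposite, its quinidine-derived pseudo-enantiomer is used instead.

**Step 1**
Reactants: 1 acetylacetone (pentane-2,4-dione); 2 prenyl bromide (1-bromo-3-methylbut-2-ene)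
Product: 3 3-(3-methylbut-2-en-1-yl)pentane-2,4-dione
Conditions: K2CO3, acetone, reflux
Reagents that add atoms: none
Why: SN2 C-alkylation of the stabilised diketone enolate by a reactive allylic bromide; no stereocentre is formed.

**Step 2**
Reactants: 3 3-(3-methylbut-2-en-1-yl)pentane-2,4-dione; 4 (E)-pent-3-en-2-one
Product: 7 (4R,5R)-4-acetyl-3,5-dimethyl-4-(3-methylbut-2-en-1-yl)cyclohex-2-en-1-one, via triketone Michael adduct 5 (not isolated), via ketol 6 (not isolated)
Conditions: 9-amino-9-deoxy-epi-quinine (20 mol %), CF3CO2H (40 mol %), toluene, 40 °C then 80 °C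
Reagents that add atoms: none
Why: Organocatalytic Robinson annulation: the diketone adds to one face of the chiral iminium ion of 4 to set the C5 methine as R (catalyst control), and the side-chain enamine then closes onto one acetyl group through a chair with the C5 methyl and the prenyl CH2 equatorial and the spectator acetyl axial, which places acetyl cis to methyl (4R) before dehydration.

**Step 3**
Reactants: 7 (4R,5R)-4-acetyl-3,5-dimethyl-4-(3-methylbut-2-en-1-yl)cyclohex-2-en-1-one
Product: 9 (3S,5R,10R)-6,10-dimethyl-3-(prop-1-en-2-yl)spiro[4.5]dec-6-ene-1,8-dione, via lithium enolate 8 (not isolated)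
Conditions: LiN(iPr)2 (1.05 equiv), THF, −78 °C; then Cu(O2CCH(C2H5)C4H9)2 (2.2 equiv), −78 → 0 °C
Reagents that add atoms: none
Why: Proposed new method: LiN(iPr)2 removes a proton from the acetyl methyl group (the only primary α-position; the ring α′-CH2 is flanked by the C5 methine and the quaternary C4), the divalent copper carboxylate oxidises the enolate to an electrophilic α-keto radical (a one-electron enolonium equivalent) that closes 5-exo onto the nucleophilic prenyl alkene, and a second copper carboxylate converts the tertiary radical into the less substituted alkene by β-hydride loss from a methyl group, so two carbons that are both nucleophilic by nature are joined and the isopropenyl group and C3 arise together, the side chain expected on the face of the new ring next to the flat C6 alkene arm and away from the C10 methine arm (3S); the closest known reactions are copper- or iron-mediated oxidative enolate couplings, ferrocenium-mediated oxidative radical cyclisations of enolates and Mn(OAc)3/Cu(OAc)2 oxidative free-radical cyclisations with Hofmann-selective termination.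

**Step 4**
Reactants: 9 (3S,5R,10R)-6,10-dimethyl-3-(prop-1-en-2-yl)spiro[4.5]dec-6-ene-1,8-dione
Product: 10 (1R,3S,5R,10R)-1-hydroxy-6,10-dimethyl-3-(prop-1-en-2-yl)spiro[4.5]dec-6-en-8-one
Conditions: NaBH4, MeOH/CH2Cl2 (1:1), −78 °C
Reagents that add atoms: none
Why: Chemoselective borohydride reduction: at low temperature the saturated cyclopentanone reacts faster than the β,β-disubstituted enone, and hydride enters C1 from the face next to the flat C6 arm, away from the C10 methine arm (whose methyl and C9 are gauche to C1), giving the 1R alcohol cis to C10 and trans to the isopropenyl group.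

**Step 5**
Reactants: 10 (1R,3S,5R,10R)-1-hydroxy-6,10-dimethyl-3-(prop-1-en-2-yl)spiro[4.5]dec-6-en-8-one
Product: 11 (1R,3S,5R,10R)-6,10-dimethyl-8-oxo-3-(prop-1-en-2-yl)spiro[4.5]dec-6-en-1-yl 2-methylpropanoate
Conditions: (iPrCO)2O, DMAP (cat.), pyridine, 40 °C
Reagents that add atoms: isobutyric anhydride, CC(C)C(=O)OC(=O)C(C)C
Why: DMAP-catalysed acylation (nucleophilic catalysis) of the hindered secondary alcohol, with retention at C1.

**Step 6**
Reactants: 11 (1R,3S,5R,10R)-6,10-dimethyl-8-oxo-3-(prop-1-en-2-yl)spiro[4.5]dec-6-en-1-yl 2-methylpropanoate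
Product: 12 (1R,3S,5R,9R,10S)-9-(acetyloxy)-6,10-dimethyl-8-oxo-3-(prop-1-en-2-yl)spiro[4.5]dec-6-en-1-yl 2-methylpropanoate
Conditions: Mn(OAc)3·2H2O (3 equiv), benzene, reflux (Dean–Stark)
Reagents that add atoms: manganese triacetate, CC(=O)[O-].CC(=O)[O-].CC(=O)[O-].[Mn+3]
Why: α′-Acetoxylation of an enone with Mn(OAc)3 (trivalent manganese enolate, acetate transfer) can only occur at C9, the sole enolisable α′ position, and the acetate enters trans to the neighbouring C10 methyl (9R), the diequatorial arrangement that is also favoured on equilibration; isolated alkenes and esters tolerate these conditions.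

**Compound list**
1 | acetylacetone (pentane-2,4-dione) | CC(=O)CC(C)=O | starting material
2 | prenyl bromide (1-bromo-3-methylbut-2-ene) | CC(C)=CCBr | starting material
3 | 3-(3-methylbut-2-en-1-yl)pentane-2,4-dione | CC(=O)C(CC=C(C)C)C(C)=O | intermediate
4 | (E)-pent-3-en-2-one | C/C=C/C(C)=O | starting material
5 | (4R)-3-acetyl-4-methyl-3-(3-methylbut-2-en-1-yl)heptane-2,6-dione | CC(=O)C[C@@H](C)C(CC=C(C)C)(C(C)=O)C(C)=O | intermediate
6 | (4R,5R)-4-acetyl-3-hydroxy-3,5-dimethyl-4-(3-methylbut-2-en-1-yl)cyclohexan-1-one (C3 epimers) | CC(=O)[C@@]1(CC=C(C)C)C(C)(O)CC(=O)C[C@H]1C | intermediate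
7 | (4R,5R)-4-acetyl-3,5-dimethyl-4-(3-methylbut-2-en-1-yl)cyclohex-2-en-1-one | CC(=O)[C@@]1(CC=C(C)C)C(C)=CC(=O)C[C@H]1C | intermediate
8 | lithium 1-[(1R,6R)-2,6-dimethyl-1-(3-methylbut-2-en-1-yl)-4-oxocyclohex-2-en-1-yl]ethen-1-olate | [Li+].C=C([O-])[C@@]1(CC=C(C)C)C(C)=CC(=O)C[C@H]1C | intermediate
9 | (3S,5R,10R)-6,10-dimethyl-3-(prop-1-en-2-yl)spiro[4.5]dec-6-ene-1,8-dione | C=C(C)[C@@H]1CC(=O)[C@@]2(C1)C(C)=CC(=O)C[C@H]2C | intermediate
10 | (1R,3S,5R,10R)-1-hydroxy-6,10-dimethyl-3-(prop-1-en-2-yl)spiro[4.5]dec-6-en-8-one | C=C(C)[C@@H]1C[C@@H](O)[C@@]2(C1)C(C)=CC(=O)C[C@H]2C | intermediate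
11 | (1R,3S,5R,10R)-6,10-dimethyl-8-oxo-3-(prop-1-en-2-yl)spiro[4.5]dec-6-en-1-yl 2-methylpropanoate | C=C(C)[C@@H]1C[C@@H](OC(=O)C(C)C)[C@@]2(C1)C(C)=CC(=O)C[C@H]2C | intermediate
12 | (1R,3S,5R,9R,10S)-9-(acetyloxy)-6,10-dimethyl-8-oxo-3-(prop-1-en-2-yl)spiro[4.5]dec-6-en-1-yl 2-methylpropanoate | C=C(C)[C@@H]1C[C@@H](OC(=O)C(C)C)[C@@]2(C1)C(C)=CC(=O)[C@H](OC(C)=O)[C@H]2C | target

**Totals**
Total step count: 6. Longest linear sequence: 6 steps (1 → 12).

**Steps most likely to fail, with fallbacks**

Step 3. The risks are three: deprotonation at the ring α′-CH2 instead of the acetyl methyl, transannular aldol addition of the enolate to the C1 carbonyl of ring B before oxidation, and formation of the C3 epimer, since 1,3-induction from the spiro centre is modest and its sense is uncertain. The fallback sets out from 7 and builds ring A without the oxidative closure. Ozonolysis of the electron-rich prenyl alkene (O3, pyridine, CH2Cl2, −78 °C; then Me2S) leaves the enone untouched and gives 2-[(1R,6R)-1-acetyl-2,6-dimethyl-4-oxocyclohex-2-en-1-yl]acetaldehyde F2. Intramolecular aldol condensation (KOH, MeOH) gives (5R,10R)-6,10-dimethylspiro[4.5]deca-2,6-diene-1,8-dione F3. A rhodium-catalysed 1,4-addition of potassium isopropenyltrifluoroborate ([Rh(acac)(C2H4)2], (S)-BINAP, dioxane/H2O) then sets C3 under ligand control, the ligand enantiomer chosen by analogy with cyclopent-2-enone; the β,β-disubstituted ring B enone is inert. The fallback returns to the route at 9.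

Step 2. The donor is hindered (a quaternary carbon is formed next to a tertiary one), so rate, enantioselectivity, the choice between the two acetyl groups and the alternative aldol mode are all uncertain. The fallback sets out from 1. Acetylacetone itself, an established donor class for iminium catalysis, is added to 4 with the same amine salt at room temperature and the reaction is stopped at the Michael stage to give (4R)-3-acetyl-4-methylheptane-2,6-dione F1, held as its enol. Its diketone carbon is prenylated under Tsuji–Trost conditions (Pd(PPh3)4, prenyl methyl carbonate, THF) to give triketone 5, and pyrrolidine/AcOH closes 5 to 7, where the fallback returns to the route.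

Step 4. The hindered cyclopentanone may react no faster than the enone, or hydride may enter from the other face. The fallback sets out from 9 and accepts the epimeric alcohol (1S,3S,5R,10R)-1-hydroxy-6,10-dimethyl-3-(prop-1-en-2-yl)spiro[4.5]dec-6-en-8-one F4, obtained with a bulky hydride such as LiBH(sBu)3. It is esterified with inversion by a Mitsunobu reaction with isobutyric acid (PPh3, DIAD, toluene), and the fallback returns to the route at 11.

**Further compounds**
F1 | step 2 | (4R)-3-acetyl-4-methylheptane-2,6-dione | CC(=O)C[C@@H](C)C(C(C)=O)C(C)=O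
F2 | step 3 | 2-[(1R,6R)-1-acetyl-2,6-dimethyl-4-oxocyclohex-2-en-1-yl]acetaldehyde | CC(=O)[C@@]1(CC=O)C(C)=CC(=O)C[C@H]1C
F3 | step 3 | (5R,10R)-6,10-dimethylspiro[4.5]deca-2,6-diene-1,8-dione | C1=CC(=O)[C@@]2(C1)C(C)=CC(=O)C[C@H]2C
F4 | step 4 | (1S,3S,5R,10R)-1-hydroxy-6,10-dimethyl-3-(prop-1-en-2-yl)spiro[4.5]dec-6-en-8-one | C=C(C)[C@@H]1C[C@H](O)[C@@]2(C1)C(C)=CC(=O)C[C@H]2C
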